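## Structural features

Atoms are numbered as in a 2,3-seco-aromadendrane: the cycloheptane is C1–C5–C6–C7–C8–C9–C10, the cyclopropane is C6–C7–C11, the dihydropyran is O–C2–C1–C5–C4=C3, the oxepane is C11–C12–O–C15–C4–C5–C6, C13 is the exo CH2OAc on C11 and C14 the methyl on C10. The carbocycle therefore carries three further rings: a cis-fused cyclopropane, a cis-fused 2-acetoxy-3,4-dihydro-2H-pyran at C1–C5, and an oxepane that is trans-fused at C5–C6 and ties C4 to the endo carbon on C11. Five contiguous stereocentres run round the seven-membered ring (C10, C1, C5, C6, C7): H1 and H5 are cis, the carbon substituents C2 and C4 and the tertiary hydroxyl on C10 lie on one face, and C11 and C14 lie on the other. Quaternary C11 is stereogenic only because its two CH2O arms differ (endo C12 in the ether, exo C13 as acetate), and anomeric C2 carries its acetate trans to the C1–C10 bond. Fragile groups are the enol ether acetal with its anomeric acetate, the allylic C15–O bond (a vinylogous acetal), C1–H once C2 is a carbonyl, and the tertiary alcohol β to C2. The real difficulty is the cis C1/C5 pair inside a seven-membered ring on which every other position must later be differentiated, together with the trans-bridging oxepane and the endo/exo problem at C11. The key step exploits that, once C11 and C14 are taken off, the carbocycle is a cyclohepta-1,4-diene in disguise: C10 is an enol carbon (C9=C10–O), C6=C7 is the alkene that the cyclopropane will occupy, C8 is the single sp3 carbon between them and C1/C5 is the vicinal sp3 pair on the far side, which is the retron of a cis-divinylcyclopropane Cope rearrangement. In one sentence, the route is a rhodium-carbenoid cyclopropanation of an acyclic 1-substituted butadiene by an acyclic 2-siloxyvinyl diazoester with [3,3] shift of the resulting cis-divinylcyclopropane, which does not describe the usual plan of cleaving a preformed hydroazulene or cyclopropanating a conventionally cyclised ring.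

## Logic of the disconnections

**24 to 23.** The two acyl C–O bonds (at O13 and at the anomeric O on C2) are cut. The anomeric acetate is the most labile group and belongs at the very end. This removes both esters and leaves a lactol. The forward step must acetylate the primary and the anomeric hydroxyl but not the tertiary one on C10, and must give the anomer with the acetate trans to C1–C10.

**23 to 20.** Three bonds are cut: the hemiacetal bond O–C2, the ether bond O12–C15 and the C4–C15 bond, so that C15 leaves the molecule as a one-carbon aldehyde reagent. C15 sits β to the C3 carbonyl, so it is an α-methylene carbon in retrosynthesis, and the ether is a conjugate addition of a hydroxyl to that methylene. Only the endo CH2OH on C11 can reach C15, so the ring closure itself assigns the configuration of C11. Both heterocycles, C15 and the C11 stereocentre vanish; 20 is a carbocyclic 1,5-dialdehyde diol. The forward step must methylenate only the unhindered CH2 next to the C3 aldehyde, add the primary endo hydroxyl rather than the tertiary C10 hydroxyl, and end in the enol-lactol.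

**20 to 16 (through 19, 18, 17).** No skeletal bond is cut. The C2 and C3 aldehydes go back to primary alcohols (C2 as a benzyl ether), and the cyclopropane diol is masked as an acetonide while they are oxidised. This lets all three CH2O groups that are not aldehydes come from esters by one hydride reduction. The forward steps must oxidise a 1,5-diol to the dialdehyde without lactone formation and without epimerising C1.

**16 to 14 (through 15).** The C10–C14 bond is cut. A tertiary methyl carbinol is the retron of a ketone and a methyl nucleophile, and the benzyloxy group on C2 is placed to chelate. The C10 stereocentre is removed. The forward step must attack the ketone face syn to H1 and must leave three esters alone.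

**14 to 10 and 11 (through 12).** The C6–C11 and C7–C11 bonds are cut. A cyclopropane carrying two CH2O groups is a malonate carbene added to a cis alkene; at this stage the two arms are identical esters, so C11 is not yet a stereocentre. C6, C7 and three carbons are removed, leaving the monocyclic diene 10. The carbenoid must choose the C6=C7 alkene over the tetrasubstituted push–pull enol ether, and the face anti to the side chains on C5 and C1.

**10 to 6 and 8 (through 9), the key disconnection.** The C1–C5 bond is cut and the C7–C9 bond is re-formed (retro-Cope to the cis-divinylcyclopropane 9); then C8–C9 and C7–C9 are cut (retro-cyclopropanation). The seven-membered ring and both of its first stereocentres fall back to two achiral, acyclic pieces of five and six carbons. The forward step must cyclopropanate only the terminal alkene of 8, give the cis-divinyl isomer, select one alkene face under catalyst control, and start from a Z enol ether and an E diene so that the boat transition state delivers the cis C1/C5 pair.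

**6 to 1 and 2 (through 5, 4, 3); 8 to 7.** The O–Si bond, the diazo group and the C9–C10 bond are cut in turn, which leads to the acid 1 and the malonate equivalent 2. Diene 8 is the deconjugated isomer of 7. These are standard operations; the only demands are the Z geometry of 6 and the E geometry of 8.

## Other disconnections considered

**Alternative 1:** (the first that comes to mind) Cut the C2–O–C3 unit back to a C2=C3 alkene, that is, oxidative cleavage of the cyclopentene in an oxygenated aromadendr-2-ene A1 to the seco-dialdehyde A2, followed by enol-lactol closure and acetylation. This copies the presumed origin of the seco skeleton. The ground against it is structural: A1 already holds the hydroazulene, the cyclopropane with both oxidised arms, the oxepane and every carbocyclic stereocentre. The cleavage therefore removes no difficulty, and the synthesis of A1 is the whole problem. The chosen plan builds the C1/C5 pair and the ring in one step and never needs the five-membered ring.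

**Alternative 2:** Cut C1–C5 and O–C2 together, an intramolecular inverse-demand hetero-Diels–Alder reaction of the enal A3 (a cyclopropane-fused dihydrooxepine carbaldehyde with a tethered enol acetate) that would close the pyran and the cycloheptane at once and give the target directly. It is attractive on paper. The grounds against it are three. The tether from C7 must reach the face of C5 anti to C7 on the oxepine to give the trans 7/7 fusion, and nothing in A3 enforces this. A seven-membered ring must form from an unactivated enal and a poorly nucleophilic enol acetate. A3 itself needs the C11 quaternary centre and the remote C10 carbinol to be set without any relay from ring stereocentres. The chosen plan relays C10, C6, C7 and C11 from C1/C5 in turn.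

**Alternative 3:** Cut C6–C11 and C7–C11 intramolecularly: a rhodium carbenoid from the diazomalonate A4, tethered through the C15 oxygen, would close the cyclopropane and the seven-membered ring (as lactone A5) in one step and fix C11 by the tether. The grounds against it are mechanistic. The carbenoid lies five atoms from the tertiary C4–H, and insertion there to a γ-lactone should outrun a seven-membered closure. A tether anchored on C4 should deliver the carbon to the face of C6=C7 syn to C4, whereas the target has C11 anti. The lactone carbonyl would then have to be reduced to CH2 beside a second ester. The chosen intermolecular cyclopropanation uses the same C5 substituent as a shield and gives the anti relation directly.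

Key step: step 5

Remarks on the chemistry (assumptions):
- The sense of induction of the chiral dirhodium catalyst in step 5 is assigned by analogy with simpler dienes; if it is the opposite, the enantiomeric catalyst is used and nothing else changes.
- Dimethyl diazomalonate 11 is taken as purchasable; otherwise it is one diazo transfer from dimethyl malonate.
- The dialdehydes 19–22 are written in the open form; they equilibrate with cyclic hemiacetals.

## Steps

Step 1
Reactants: 1 3-(benzyloxy)propanoic acid; 2 Meldrum's acid (2,2-dimethyl-1,3-dioxane-4,6-dione)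
Product: 4 2-(trimethylsilyl)ethyl 5-(benzyloxy)-3-oxopentanoate, via acyl Meldrum's acid 3 (not isolated)
Conditions: DCC, DMAP, CH2Cl2, 0 °C to rt; filter; then Me3SiCH2CH2OH, toluene, 90 °C
Reagents that add atoms: 2-(trimethylsilyl)ethanol, C[Si](C)(C)CCO
Why: C-acylation of Meldrum's acid by the carbodiimide-activated acid gives 3, which on heating loses acetone and CO2 to an acylketene that the alcohol traps as the β-keto ester; no stereocentre is formed and the silylethyl ester is chosen so that it can later be removed by fluoride.

Step 2
Reactants: 4 2-(trimethylsilyl)ethyl 5-(benzyloxy)-3-oxopentanoate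
Product: 5 2-(trimethylsilyl)ethyl 5-(benzyloxy)-2-diazo-3-oxopentanoate
Conditions: p-ABSA, Et3N, MeCN, 0 °C to rt
Reagents that add atoms: 4-acetamidobenzenesulfonyl azide (p-ABSA), CC(=O)Nc1ccc(cc1)S(=O)(=O)N=[N+]=[N-]
Why: Regitz diazo transfer to the doubly activated methylene; the benzyl ether and the ester are inert.

Step 3
Reactants: 5 2-(trimethylsilyl)ethyl 5-(benzyloxy)-2-diazo-3-oxopentanoate
Product: 6 2-(trimethylsilyl)ethyl (3Z)-5-(benzyloxy)-3-[(tert-butyldimethylsilyl)oxy]-2-diazopent-3-enoate
Conditions: TBSOTf, Et3N, CH2Cl2, 0 °C
Reagents that add atoms: tert-butyldimethylsilyl trifluoromethanesulfonate (TBSOTf), CC(C)(C)[Si](C)(C)OS(=O)(=O)C(F)(F)F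
Why: Soft enolisation of the ketone toward its only enolisable side and O-silylation; the Z enol ether (CH2OBn arm trans to the diazo carbon) is expected because it keeps that arm away from the bulky diazoester, and it is the geometry the Cope step needs.

Step 4
Reactants: 7 ethyl sorbate (ethyl (2E,4E)-hexa-2,4-dienoate)
Product: 8 ethyl (3E)-hexa-3,5-dienoate
Conditions: LDA, HMPA, THF, −78 °C; then AcOH, −78 °C
Reagents that add atoms: none
Why: Kinetic deconjugation: γ-deprotonation gives the extended dienolate, which is protonated at the α-carbon to the β,γ-unsaturated ester, leaving a terminal diene whose inner double bond keeps the E geometry.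

Step 5
Reactants: 6 2-(trimethylsilyl)ethyl (3Z)-5-(benzyloxy)-3-[(tert-butyldimethylsilyl)oxy]-2-diazopent-3-enoate; 8 ethyl (3E)-hexa-3,5-dienoate
Product: 10 2-(trimethylsilyl)ethyl (3S,4R)-3-[(benzyloxy)methyl]-2-[(tert-butyldimethylsilyl)oxy]-4-(2-ethoxy-2-oxoethyl)cyclohepta-1,5-diene-1-carboxylate (side chains cis), via cis-divinylcyclopropane 9 (not isolated)
Conditions: Rh2(R-PTAD)4 (dirhodium tetrakis[(R)-N-phthaloyl-(1-adamantyl)glycinate], 1 mol %), 8 (3 equiv), hexanes, −20 °C, slow addition of 6; then rt to 50 °C
Reagents that add atoms: none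
Why: The catalyst decomposes 6 to a donor/acceptor rhodium vinylcarbenoid, which adds to the terminal alkene of 8 (C7=C8) in a concerted asynchronous [2+1] closure with the dienyl residue cis to the vinyl group, so that the cis-divinylcyclopropane 9 is formed. 9 then undergoes a [3,3] sigmatropic (Cope) shift through the boat transition state open to cis-divinylcyclopropanes: C7–C9 breaks, C1–C5 forms, and the three-membered ring expands to the seven-membered ring (a ring expansion, not an end-to-end cyclisation). The closest known reaction type is the dirhodium-catalysed tandem cyclopropanation/Cope rearrangement (formal [4+3] cycloaddition) of 2-siloxyvinyl diazoacetates with 1-substituted butadienes. C1 and C5 are created in the Cope step; their cis relation follows from the boat geometry, in which the substituents on both vinyl termini (CH2OBn on the Z enol ether, CH2CO2Et on the E diene) point away from the cyclopropane CH2. Their absolute configuration is relayed from the two cyclopropane stereocentres, which the chiral carboxylate ligands set when they select the alkene face attacked by the carbenoid; the concerted shift transfers it without loss. The step needs site selectivity for the terminal alkene (the internal E alkene is nearly inert to this bulky carbenoid), cis selectivity in the cyclopropanation (general for donor/acceptor carbenoids), no reaction at the vinylogous carbon (suppressed by the internal siloxy group) and geometrically pure partners (secured in steps 3 and 4). The product already carries the C10 oxygen as an enol ether, the C6=C7 alkene for the cyclopropane, the C8 methylene and both side chains.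

Step 6
Reactants: 10 cycloheptadiene from step 5; 11 dimethyl diazomalonate
Product: 12 8,8-dimethyl 5-[2-(trimethylsilyl)ethyl] 3-[(benzyloxy)methyl]-4-[(tert-butyldimethylsilyl)oxy]-2-(2-ethoxy-2-oxoethyl)bicyclo[5.1.0]oct-4-ene-5,8,8-tricarboxylate (cyclopropane anti to both side chains)
Conditions: Rh2(esp)2 (dirhodium bis(α,α,α',α'-tetramethyl-1,3-benzenedipropanoate), 1 mol %), 11 (2 equiv, slow addition), CH2Cl2, 40 °C
Reagents that add atoms: none
Why: Rhodium-carbenoid cyclopropanation of the cis-disubstituted C6=C7 alkene; the other alkene is a tetrasubstituted, ester-bearing enol ether and should not react, and 10 has no O–H bond to intercept the carbenoid. C6 and C7 are set by approach to the face anti to the allylic C5 side chain and the cis C1 side chain; C11 carries two identical esters and is not yet stereogenic.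

Step 7
Reactants: 12 cyclopropanated silyl enol ether from step 6
Product: 14 dimethyl 3-[(benzyloxy)methyl]-2-(2-ethoxy-2-oxoethyl)-4-oxobicyclo[5.1.0]octane-8,8-dicarboxylate (2,3-side chains cis), via β-keto acid 13 (not isolated)
Conditions: TBAF (2.5 equiv), THF, 0 °C to rt; then AcOH, 40 °C
Reagents that add atoms: none
Why: Fluoride cleaves the silyl enol ether and, by attack at silicon with loss of ethene, the 2-(trimethylsilyl)ethyl ester; the β-keto acid 13 decarboxylates on mild warming. The conditions are near neutral so that C1, now α to the ketone, should keep its configuration and the β-benzyloxy group should not eliminate; the methyl and ethyl esters are untouched.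

Step 8
Reactants: 14 ketone from step 7
Product: 15 dimethyl 3-[(benzyloxy)methyl]-2-(2-ethoxy-2-oxoethyl)-4-hydroxy-4-methylbicyclo[5.1.0]octane-8,8-dicarboxylate (4-OH cis to the 3-CH2OBn group)
Conditions: MeMgBr (1.3 equiv), CH2Cl2/Et2O, −78 °C; then H2O
Reagents that add atoms: methylmagnesium bromide, C[Mg]Br
Why: Chelation-controlled Grignard addition (Cram chelate between the ketone and the β-benzyloxy oxygen): the methyl group enters from the side of H1, which puts the new hydroxyl cis to C2 as required at C10. At −78 °C the ketone should react well before the esters, and any lactone formed by closure of the new alkoxide onto the ethyl ester converges in step 9.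

Step 9
Reactants: 15 tertiary alcohol from step 8
Product: 16 {3-[(benzyloxy)methyl]-4-hydroxy-2-(2-hydroxyethyl)-4-methylbicyclo[5.1.0]octane-8,8-diyl}dimethanol
Conditions: LiAlH4 (excess), THF, 0 °C to rt; aqueous NaOH work-up
Reagents that add atoms: none
Why: Hydride reduction of all three esters gives C12–OH, C13–OH and C3–OH in one operation; the benzyl ether, the tertiary alcohol and the cyclopropane are inert.

Step 10
Reactants: 16 tetraol from step 9
Product: 17 3-[(benzyloxy)methyl]-2-(2-hydroxyethyl)-2',2',4-trimethylspiro[bicyclo[5.1.0]octane-8,5'-[1,3]dioxan]-4-ol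
Conditions: Me2C(OMe)2, PPTS (cat.), acetone, rt; aq NaHCO3 work-up
Reagents that add atoms: 2,2-dimethoxypropane, COC(C)(C)OC
Why: Ketal exchange; only the 1,3-diol on C11 can form a six-membered acetonide, so C12–OH and C13–OH are masked together while C3–OH stays free.

Step 11
Reactants: 17 acetonide from step 10
Product: 18 3-(hydroxymethyl)-2-(2-hydroxyethyl)-2',2',4-trimethylspiro[bicyclo[5.1.0]octane-8,5'-[1,3]dioxan]-4-ol
Conditions: H2 (1 atm), Pd(OH)2/C, EtOAc, rt
Reagents that add atoms: none
Why: Hydrogenolysis of the benzyl ether frees C2–OH; there is no alkene left, and the acetonide and the unactivated cyclopropane should survive neutral conditions.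

Step 12
Reactants: 18 triol from step 11
Product: 19 4-hydroxy-2',2',4-trimethyl-2-(2-oxoethyl)spiro[bicyclo[5.1.0]octane-8,5'-[1,3]dioxane]-3-carbaldehyde
Conditions: (COCl)2, DMSO, CH2Cl2, −78 °C; then Et3N, −78 to −30 °C; pH 7 work-up
Reagents that add atoms: none
Why: Swern oxidation activates both primary hydroxyls before base is added, so the 1,5-diol should go to the dialdehyde rather than through a lactol to a lactone; the tertiary alcohol cannot be oxidised, and the low temperature protects C1.

Step 13
Reactants: 19 dialdehyde acetonide from step 12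
Product: 20 4-hydroxy-8,8-bis(hydroxymethyl)-4-methyl-2-(2-oxoethyl)bicyclo[5.1.0]octane-3-carbaldehyde
Conditions: AcOH/H2O/THF (3:1:1), 35 °C
Reagents that add atoms: none
Why: Acid hydrolysis of the ketal frees the cyclopropane diol; dilute acetic acid should neither enolise C1 nor dehydrate the tertiary alcohol.

Step 14
Reactants: 20 diol dialdehyde from step 13
Product: 23 12,15-epoxy-2,3-seco-aromadendr-3-ene-2,10,13-triol 2,3-cyclic hemiacetal (lactol; anomers), via α-methylene dialdehyde 21 (not isolated), via oxepane dialdehyde 22 (not isolated)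
Conditions: 37% aq HCHO (1.2 equiv), pyrrolidine (20 mol %), EtCO2H (20 mol %), i-PrOH, 45 °C
Reagents that add atoms: formaldehyde, C=O
Why: Three reversible amine/acid-mediated events should run in sequence: enamine formation at the unhindered C3 aldehyde, Mannich reaction with the formaldehyde iminium ion and elimination give the α-methylene aldehyde 21 (the C2 aldehyde is α-branched and flanked by quaternary C10, so it should not compete); the endo CH2OH on C11, the only primary hydroxyl that can reach C15, then adds in an oxa-Michael reaction to close the trans-fused oxepane 22. The C3 aldehyde of 22, now enolisable at C4, closes onto the C2 aldehyde to the enol-lactol 23; an adduct of the tertiary C10 hydroxyl at C15 could not reach this sink because it would need a bridgehead double bond (Bredt's rule). C11 becomes stereogenic here by the ring constraint alone, and C4 ends sp2, so its transient configuration is irrelevant.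

Step 15
Reactants: 23 lactol from step 14
Product: 24 target CNP0250836.3 (2,13-di-O-acetyl-12,15-epoxy-2,3-seco-aromadendr-3-ene-2,10,13-triol 2,3-cyclic acetal)
Conditions: Ac2O (3 equiv), pyridine, DMAP (cat.), CH2Cl2, 0 °C
Reagents that add atoms: acetic anhydride, CC(=O)OC(C)=O
Why: Acylation of the primary C13 hydroxyl and of the anomeric hydroxyl; the tertiary C10 hydroxyl should not react at 0 °C. The anomeric acetate is expected trans to the C1–C10 bond, the pseudoaxial position favoured by the anomeric effect and by the neighbouring substituent, since the lactol anomers interconvert under the basic conditions.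

## Compound list

1 | 3-(benzyloxy)propanoic acid | OC(=O)CCOCc1ccccc1 | starting material
2 | Meldrum's acid | CC1(C)OC(=O)CC(=O)O1 | starting material
3 | 5-[3-(benzyloxy)-1-hydroxypropylidene]-2,2-dimethyl-1,3-dioxane-4,6-dione | CC1(C)OC(=O)C(=C(O)CCOCc2ccccc2)C(=O)O1 | intermediate (not isolated)
4 | 2-(trimethylsilyl)ethyl 5-(benzyloxy)-3-oxopentanoate | C[Si](C)(C)CCOC(=O)CC(=O)CCOCc1ccccc1 | intermediate
5 | 2-(trimethylsilyl)ethyl 5-(benzyloxy)-2-diazo-3-oxopentanoate | C[Si](C)(C)CCOC(=O)C(=[N+]=[N-])C(=O)CCOCc1ccccc1 | intermediate
6 | 2-(trimethylsilyl)ethyl (3Z)-5-(benzyloxy)-3-[(tert-butyldimethylsilyl)oxy]-2-diazopent-3-enoate | C[Si](C)(C)CCOC(=O)C(=[N+]=[N-])/C(O[Si](C)(C)C(C)(C)C)=C/COCc1ccccc1 | intermediate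
7 | ethyl sorbate | CCOC(=O)/C=C/C=C/C | starting material
8 | ethyl (3E)-hexa-3,5-dienoate | CCOC(=O)C/C=C/C=C | intermediate
9 | 2-(trimethylsilyl)ethyl 1-[(1Z)-3-(benzyloxy)-1-(tert-butyldimethylsilyloxy)prop-1-enyl]-2-[(1E)-4-ethoxy-4-oxobut-1-enyl]cyclopropane-1-carboxylate (alkenyl groups cis) | C[Si](C)(C)CCOC(=O)[C@@]1(/C(O[Si](C)(C)C(C)(C)C)=C/COCc2ccccc2)C[C@@H]1/C=C/CC(=O)OCC | intermediate (not isolated)
10 | 2-(trimethylsilyl)ethyl (3S,4R)-3-[(benzyloxy)methyl]-2-[(tert-butyldimethylsilyl)oxy]-4-(2-ethoxy-2-oxoethyl)cyclohepta-1,5-diene-1-carboxylate | C[Si](C)(C)CCOC(=O)C1=C(O[Si](C)(C)C(C)(C)C)[C@H](COCc2ccccc2)[C@H](CC(=O)OCC)C=CC1 | intermediate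
11 | dimethyl diazomalonate | COC(=O)C(=[N+]=[N-])C(=O)OC | starting material
12 | 8,8-dimethyl 5-[2-(trimethylsilyl)ethyl] 3-[(benzyloxy)methyl]-4-[(tert-butyldimethylsilyl)oxy]-2-(2-ethoxy-2-oxoethyl)bicyclo[5.1.0]oct-4-ene-5,8,8-tricarboxylate | C[Si](C)(C)CCOC(=O)C1=C(O[Si](C)(C)C(C)(C)C)[C@H](COCc2ccccc2)[C@H](CC(=O)OCC)[C@@H]2[C@H](C1)C2(C(=O)OC)C(=O)OC | intermediate
13 | 3-[(benzyloxy)methyl]-2-(2-ethoxy-2-oxoethyl)-8,8-bis(methoxycarbonyl)-4-oxobicyclo[5.1.0]octane-5-carboxylic acid | O=C1[C@H](COCc2ccccc2)[C@H](CC(=O)OCC)[C@@H]2[C@H](CC1C(O)=O)C2(C(=O)OC)C(=O)OC | intermediate (not isolated)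
14 | dimethyl 3-[(benzyloxy)methyl]-2-(2-ethoxy-2-oxoethyl)-4-oxobicyclo[5.1.0]octane-8,8-dicarboxylate | O=C1[C@H](COCc2ccccc2)[C@H](CC(=O)OCC)[C@@H]2[C@H](CC1)C2(C(=O)OC)C(=O)OC | intermediate
15 | dimethyl 3-[(benzyloxy)methyl]-2-(2-ethoxy-2-oxoethyl)-4-hydroxy-4-methylbicyclo[5.1.0]octane-8,8-dicarboxylate | C[C@@]1(O)[C@H](COCc2ccccc2)[C@H](CC(=O)OCC)[C@@H]2[C@H](CC1)C2(C(=O)OC)C(=O)OC | intermediate
16 | {3-[(benzyloxy)methyl]-4-hydroxy-2-(2-hydroxyethyl)-4-methylbicyclo[5.1.0]octane-8,8-diyl}dimethanol | C[C@@]1(O)[C@H](COCc2ccccc2)[C@H](CCO)[C@@H]2[C@H](CC1)C2(CO)CO | intermediate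
17 | 3-[(benzyloxy)methyl]-2-(2-hydroxyethyl)-2',2',4-trimethylspiro[bicyclo[5.1.0]octane-8,5'-[1,3]dioxan]-4-ol | C[C@@]1(O)[C@H](COCc2ccccc2)[C@H](CCO)[C@@H]2[C@H](CC1)C23COC(C)(C)OC3 | intermediate
18 | 3-(hydroxymethyl)-2-(2-hydroxyethyl)-2',2',4-trimethylspiro[bicyclo[5.1.0]octane-8,5'-[1,3]dioxan]-4-ol | C[C@@]1(O)[C@H](CO)[C@H](CCO)[C@@H]2[C@H](CC1)C23COC(C)(C)OC3 | intermediate
19 | 4-hydroxy-2',2',4-trimethyl-2-(2-oxoethyl)spiro[bicyclo[5.1.0]octane-8,5'-[1,3]dioxane]-3-carbaldehyde | C[C@@]1(O)[C@H](C=O)[C@H](CC=O)[C@@H]2[C@H](CC1)C23COC(C)(C)OC3 | intermediate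
20 | 4-hydroxy-8,8-bis(hydroxymethyl)-4-methyl-2-(2-oxoethyl)bicyclo[5.1.0]octane-3-carbaldehyde | C[C@@]1(O)[C@H](C=O)[C@H](CC=O)[C@@H]2[C@H](CC1)C2(CO)CO | intermediate
21 | 4-hydroxy-8,8-bis(hydroxymethyl)-4-methyl-2-(3-oxoprop-1-en-2-yl)bicyclo[5.1.0]octane-3-carbaldehyde | C[C@@]1(O)[C@H](C=O)[C@H](C(=C)C=O)[C@@H]2[C@H](CC1)C2(CO)CO | intermediate (not isolated)
22 | 10,13-dihydroxy-12,15-epoxy-2,3-seco-aromadendrane-2,3-dial (C4 epimers) | OC[C@]1(COC3)[C@H]2CC[C@](C)(O)[C@H](C=O)[C@H](C3C=O)[C@@H]12 | intermediate (not isolated)
23 | 12,15-epoxy-2,3-seco-aromadendr-3-ene-2,10,13-triol 2,3-cyclic hemiacetal (anomers) | OC[C@]1(COC3)[C@H]2CC[C@](C)(O)[C@H]4[C@H](C3=COC4O)[C@@H]12 | intermediate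
24 | CNP0250836.3 | CC(=O)OC[C@@]12COCC3=CO[C@H](OC(C)=O)[C@@H]4[C@H]3[C@@H]1[C@@H]2CC[C@]4(C)O | target

## Step count and least certain steps

Total steps: 15. Longest linear sequence: 14 (steps 1–3 and 5–15); step 4 is the one-step side branch.

**Step 5 (key step).** What may go wrong: loss of enantio- or diastereocontrol because the carbenoid carries a substituent on its vinyl terminus, or incomplete [3,3] shift if part of the cyclopropane forms as the trans-divinyl isomer. Fallback (sets out from 8, returns at 14): generate the vinyl carbenoid from a propargylic ester instead of a diazo compound. Benzyloxyacetaldehyde and ethynylmagnesium bromide give 1-(benzyloxy)but-3-yn-2-ol F1, which is acetylated to the propargylic acetate F2. With 8 and a chiral gold catalyst ([DTBM-SEGPHOS](AuCl)2, AgSbF6, using the ligand enantiomer that furnishes (1R,7S)-F3), 1,2-acyloxy migration gives a gold vinylcarbenoid; cis-cyclopropanation of the terminal alkene and Cope rearrangement should give the enol acetate cycloheptadiene F3, which has no ester on C9. Cyclopropanation with 11 as in step 6 gives the cyclopropane diester F4, and ammonolysis of its enol acetate (NH3, MeOH, 0 °C) gives ketone 14 directly.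

**Step 6.** What may go wrong: slow carbene transfer to the hindered cis alkene, so that carbene dimerisation and insertion into benzylic or allylic C–H bonds take over. Fallback (sets out from 10, returns at 15): build the cyclopropane by radical addition and ring closure instead of carbene transfer. Fluoride treatment of 10 as in step 7 gives the cycloheptenone F5, and methylmagnesium bromide as in step 8 gives the tertiary alcohol F6. A Kharasch-type atom-transfer addition of dimethyl bromomalonate (Ru(bpy)3Cl2, visible light, LiBr) across C6=C7, with the malonyl group entering anti to the side chains, should give the trans bromide F7. DBU then closes the three-membered ring by intramolecular alkylation with inversion at C6, giving 15. The free hydroxyl is no obstacle to this chemistry.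

**Step 8.** What may go wrong: poor facial selectivity if the magnesium chelate does not form, or enolisation toward C1 with loss of its configuration.

**Step 14.** What may go wrong: the reversible conjugate addition does not drain to the enol-lactol because the tertiary C10 hydroxyl intercepts the α-methylene aldehyde, or the amine catalyst causes epimerisation at C1 or retro-aldol cleavage next to C10. Fallback (sets out from 17, returns at 24): close the oxepane irreversibly before any dialdehyde exists. Dess–Martin oxidation of 17 gives the aldehyde F8, and amine-catalysed α-methylenation with formaldehyde gives the enal F9. Luche reduction (NaBH4, CeCl3·7H2O) gives the allylic alcohol F10, which methyl chloroformate and pyridine convert into the allylic carbonate F11. AcOH/H2O/THF removes the acetonide to give the diol F12. Pd(PPh3)4 in THF at high dilution ionises the carbonate to a symmetrical 2-substituted allyl complex of palladium, which the primary endo hydroxyl captures (Tsuji–Trost etherification) to give the oxepane F13 with an exocyclic methylene on C4. Ac2O and pyridine then acetylate the primary C13 hydroxyl to give the acetate F14. 9-BBN followed by NaBO3·4H2O gives the primary alcohol F15 at C3, hydrogenolysis (H2, Pd(OH)2/C) gives the diol F16, and Swern oxidation gives the dialdehyde F17. PPTS in wet CH2Cl2 closes the enol-lactol F18, and acetylation as in step 15 gives 24.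

## Further compounds

F1 | step 5 | 1-(benzyloxy)but-3-yn-2-ol | OC(COCc1ccccc1)C#C
F2 | step 5 | 1-(benzyloxy)but-3-yn-2-yl acetate | CC(=O)OC(COCc1ccccc1)C#C
F3 | step 5 | ethyl 2-{(1R,7S)-6-acetoxy-7-[(benzyloxy)methyl]cyclohepta-2,5-dien-1-yl}acetate | C1=C(OC(C)=O)[C@H](COCc2ccccc2)[C@H](CC(=O)OCC)C=CC1
F4 | step 5 | dimethyl 4-acetoxy-3-[(benzyloxy)methyl]-2-(2-ethoxy-2-oxoethyl)bicyclo[5.1.0]oct-4-ene-8,8-dicarboxylate | C1=C(OC(C)=O)[C@H](COCc2ccccc2)[C@H](CC(=O)OCC)[C@@H]2[C@H](C1)C2(C(=O)OC)C(=O)OC
F5 | step 6 | ethyl 2-{cis-7-[(benzyloxy)methyl]-6-oxocyclohept-2-en-1-yl}acetate | O=C1[C@H](COCc2ccccc2)[C@H](CC(=O)OCC)C=CCC1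
F6 | step 6 | ethyl 2-{7-[(benzyloxy)methyl]-6-hydroxy-6-methylcyclohept-2-en-1-yl}acetate (OH cis to CH2OBn) | C[C@@]1(O)[C@H](COCc2ccccc2)[C@H](CC(=O)OCC)C=CCC1
F7 | step 6 | dimethyl 2-{4-[(benzyloxy)methyl]-2-bromo-3-(2-ethoxy-2-oxoethyl)-5-hydroxy-5-methylcycloheptyl}malonate (malonyl and Br trans) | C[C@@]1(O)[C@H](COCc2ccccc2)[C@H](CC(=O)OCC)[C@H](Br)[C@H](CC1)C(C(=O)OC)C(=O)OC
F8 | step 14 | 2-{3-[(benzyloxy)methyl]-4-hydroxy-2',2',4-trimethylspiro[bicyclo[5.1.0]octane-8,5'-[1,3]dioxan]-2-yl}acetaldehyde | C[C@@]1(O)[C@H](COCc2ccccc2)[C@H](CC=O)[C@@H]2[C@H](CC1)C23COC(C)(C)OC3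
F9 | step 14 | 2-{3-[(benzyloxy)methyl]-4-hydroxy-2',2',4-trimethylspiro[bicyclo[5.1.0]octane-8,5'-[1,3]dioxan]-2-yl}prop-2-enal | C[C@@]1(O)[C@H](COCc2ccccc2)[C@H](C(=C)C=O)[C@@H]2[C@H](CC1)C23COC(C)(C)OC3
F10 | step 14 | 3-[(benzyloxy)methyl]-2-(3-hydroxyprop-1-en-2-yl)-2',2',4-trimethylspiro[bicyclo[5.1.0]octane-8,5'-[1,3]dioxan]-4-ol | C[C@@]1(O)[C@H](COCc2ccccc2)[C@H](C(=C)CO)[C@@H]2[C@H](CC1)C23COC(C)(C)OC3
F11 | step 14 | methyl carbonate of F10 at the allylic hydroxyl | C[C@@]1(O)[C@H](COCc2ccccc2)[C@H](C(=C)COC(=O)OC)[C@@H]2[C@H](CC1)C23COC(C)(C)OC3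
F12 | step 14 | 2-{3-[(benzyloxy)methyl]-4-hydroxy-8,8-bis(hydroxymethyl)-4-methylbicyclo[5.1.0]octan-2-yl}prop-2-enyl methyl carbonate | C[C@@]1(O)[C@H](COCc2ccccc2)[C@H](C(=C)COC(=O)OC)[C@@H]2[C@H](CC1)C2(CO)CO
F13 | step 14 | 2-O-benzyl-12,15-epoxy-2,3-seco-aromadendr-4(3)-ene-2,10,13-triol (exocyclic methylene on C4) | OC[C@]1(COC3)[C@H]2CC[C@](C)(O)[C@H](COCc4ccccc4)[C@H](C3=C)[C@@H]12
F14 | step 14 | 13-O-acetyl derivative of F13 | CC(=O)OC[C@]1(COC3)[C@H]2CC[C@](C)(O)[C@H](COCc4ccccc4)[C@H](C3=C)[C@@H]12
F15 | step 14 | 13-O-acetyl-2-O-benzyl-12,15-epoxy-2,3-seco-aromadendrane-2,3,10,13-tetrol (C4 epimers) | CC(=O)OC[C@]1(COC3)[C@H]2CC[C@](C)(O)[C@H](COCc4ccccc4)[C@H](C3CO)[C@@H]12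
F16 | step 14 | 13-O-acetyl-12,15-epoxy-2,3-seco-aromadendrane-2,3,10,13-tetrol (C4 epimers) | CC(=O)OC[C@]1(COC3)[C@H]2CC[C@](C)(O)[C@H](CO)[C@H](C3CO)[C@@H]12
F17 | step 14 | 13-acetoxy-10-hydroxy-12,15-epoxy-2,3-seco-aromadendrane-2,3-dial (C4 epimers) | CC(=O)OC[C@]1(COC3)[C@H]2CC[C@](C)(O)[C@H](C=O)[C@H](C3C=O)[C@@H]12
F18 | step 14 | 13-O-acetyl-12,15-epoxy-2,3-seco-aromadendr-3-ene-2,10,13-triol 2,3-cyclic hemiacetal (anomers) | CC(=O)OC[C@]1(COC3)[C@H]2CC[C@](C)(O)[C@H]4[C@H](C3=COC4O)[C@@H]12
A1 | alternative 1 | 13-acetoxy-12,15-epoxyaromadendr-2-en-10-ol (cyclopentene precursor) | CC(=O)OC[C@]1(COC3)[C@H]2CC[C@](C)(O)[C@H]4[C@H](C3C=C4)[C@@H]12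
A2 | alternative 1 | 13-acetoxy-10-hydroxy-12,15-epoxy-2,3-seco-aromadendrane-2,3-dial | CC(=O)OC[C@]1(COC3)[C@H]2CC[C@](C)(O)[C@H](C=O)[C@H](C3C=O)[C@@H]12
A3 | alternative 2 | cyclopropane-fused dihydrooxepine carbaldehyde with tethered (E)-enol acetate | CC(=O)OC[C@@]12COCC(C=O)=C[C@@H]1[C@@H]2CC[C@](C)(O)/C=C/OC(C)=O
A4 | alternative 3 | 3-(benzyloxy)-2-{7-[(benzyloxy)methyl]-6-hydroxy-6-methylcyclohept-2-en-1-yl}propyl methyl 2-diazomalonate | C[C@@]1(O)[C@H](COCc2ccccc2)[C@H](C(COCc2ccccc2)COC(=O)C(=[N+]=[N-])C(=O)OC)C=CCC1
A5 | alternative 3 | cyclopropane-fused seven-membered lactone with exo methyl ester | COC(=O)[C@]1(C(=O)OC3)[C@H]2CC[C@](C)(O)[C@H](COCc4ccccc4)[C@H](C3COCc4ccccc4)[C@@H]12
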